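**Strategy.** The route rests on cutting ring A of the chromone between C8a–C8, C6–C7 and C4a–C8a, so that the hexasubstituted benzene ring with its three different oxygens (O1 at C8a, OMe at C5, OH at C7), the C6 methyl and the C8 formyl carbon is assembled from two small pieces. A thermal cyclobutenone–siloxyalkyne benzannulation does this in one operation and leaves C4a as the only unsubstituted carbon. Its precursors are 3-methoxy-2-methylcyclobutenone and a triisopropylsiloxyalkyne whose formyl group is masked as a 5,5-dimethyl-1,3-dioxane acetal. The pyranone ring is then added by directed lithiation at C4a, acylation and one-carbon annulation.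

Key step: step 5

**Remarks on the chemistry (assumptions and design changes)**
- Locants O1 and C2–C8a are those of the chromone. The target has no stereocentre.
- The formyl group is carried as a cyclic 5,5-dimethyl-1,3-dioxane, not as an open-chain dialkyl acetal. An acetal carbon conjugated through the triple bond with the siloxy oxygen, and later flanked by a free phenol, ionises easily; the cyclic acetal recloses. The bonds formed in the benzannulation and the carbon skeletons of both partners and of the phenol are unchanged.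
- A Lewis-acid Friedel–Crafts acylation at C4a would not spare the acetal or the aryl silyl ether, and the liberated aldehyde would deactivate the ring. The C4–C4a bond is therefore made under basic conditions by directed ortho-lithiation of the methoxymethyl ether.
- Ketene is assumed to be delivered as a gas stream from the pyrolysis of acetone.
- If the acid in step 9 also loosens the silyl ether, the mixture is taken into step 10, which converges on the target.

**Route**

Step 1
Reactants: 1 1-ethoxyprop-1-yne; 2 acetone (ketene source)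
Product: 4 3-ethoxy-2-methylcyclobut-2-en-1-one, via ketene 3 (not isolated)
Conditions: ketene gas (pyrolysis of acetone, ketene lamp), CH2Cl2, 0 °C → rt
Reagents that add atoms: none
Why: Ketene–ynol ether (2+2) cycloaddition, in which the nucleophilic methyl-bearing alkyne carbon attacks the ketene carbonyl carbon, so that the ethoxy group ends at C3 and the methyl at C2 of the cyclobutenone.

Step 2
Reactants: 4 3-ethoxy-2-methylcyclobut-2-en-1-one
Product: 5 3-methoxy-2-methylcyclobut-2-en-1-one
Conditions: TsOH·H2O (cat.), MeOH (solvent), 40 °C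
Reagents that add atoms: methanol, CO
Why: Acid-catalysed alkoxy exchange of a vinylogous ester (addition of methanol at C3, loss of ethanol), driven by the large excess of methanol.

Step 3
Reactants: 6 3,3-diethoxyprop-1-yne; 7 2,2-dimethylpropane-1,3-diol
Product: 8 2-ethynyl-5,5-dimethyl-1,3-dioxane
Conditions: TsOH·H2O (cat.), cyclohexane, reflux, EtOH removed by azeotropic distillation
Reagents that add atoms: none
Why: Acid-catalysed transacetalisation, driven by removal of ethanol and by the stability of the six-membered gem-dimethyl acetal.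

Step 4
Reactants: 8 2-ethynyl-5,5-dimethyl-1,3-dioxane
Product: 11 {[(5,5-dimethyl-1,3-dioxan-2-yl)ethynyl]oxy}tri(propan-2-yl)silane, via lithium acetylide 9 (not isolated), via lithium ynolate 10 (not isolated)
Conditions: n-BuLi, THF, −78 °C; LiOOt-Bu (from t-BuOOH + LiN(SiMe3)2, THF, −78 °C), −78 → 0 °C; i-Pr3SiOTf, −78 → 0 °C; rapid filtration through Et3N-deactivated silica
Reagents that add atoms: tert-butyl hydroperoxide, CC(C)(C)OO; triisopropylsilyl trifluoromethanesulfonate, CC(C)[Si](OS(=O)(=O)C(F)(F)F)(C(C)C)C(C)C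
Why: Oxidation of a lithium acetylide by lithium tert-butyl peroxide (attack of the acetylide on the peroxide oxygen with loss of tert-butoxide) gives the ynolate, which the bulky silyl triflate traps on oxygen (known ynolate O-silylation to siloxyalkynes).

Step 5
Reactants: 5 3-methoxy-2-methylcyclobut-2-en-1-one; 11 {[(5,5-dimethyl-1,3-dioxan-2-yl)ethynyl]oxy}tri(propan-2-yl)silane
Product: 16 2-(5,5-dimethyl-1,3-dioxan-2-yl)-5-methoxy-4-methyl-3-{[tri(propan-2-yl)silyl]oxy}phenol, via vinylketene 12 (not isolated), via 4-vinylcyclobutenone 13 (not isolated), via dienylketene 14 (not isolated), via cyclohexadienone 15 (not isolated)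
Conditions: toluene, 80 → 110 °C, sealed tube, 11 in slight excess
Reagents that add atoms: none
Why: Thermal four-electron electrocyclic cleavage of the C1–C4 bond of 5 should give vinylketene 12, whose ketene carbon is attacked by the nucleophilic acetal-bearing carbon of 11 in a stepwise polar (2+2) addition to give 4-vinylcyclobutenone 13; this reopens to dienylketene 14, which closes to cyclohexadienone 15 and tautomerises to phenol 16. The closest known reaction is the Danheiser benzannulation of cyclobutenones with triisopropylsiloxyalkynes, which delivers monosilylated resorcinols. Ring A is closed by thermal disrotatory six-electron electrocyclisation of the dienylketene, which forms C4a–C8a after the (2+2) addition has formed C8a–C8 and C6–C7. No stereocentre is created, since the quaternary carbon of 13 is lost on ring opening. The step needs a single orientation of the ketene–alkyne addition, which the oxygen-induced polarisation of the ynol ether secures, so that the acetal carbon ends next to the phenol carbon and the siloxy carbon next to the methyl-bearing carbon. The donor methoxy group may slow the first ring opening, which is the risk the route accepts here.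

Step 6
Reactants: 16 2-(5,5-dimethyl-1,3-dioxan-2-yl)-5-methoxy-4-methyl-3-{[tri(propan-2-yl)silyl]oxy}phenol
Product: 17 2-[4-methoxy-6-(methoxymethoxy)-3-methyl-2-{[tri(propan-2-yl)silyl]oxy}phenyl]-5,5-dimethyl-1,3-dioxane
Conditions: MOMCl, i-Pr2NEt, CH2Cl2, 0 °C → rt
Reagents that add atoms: chloromethyl methyl ether, COCCl
Why: Williamson-type O-alkylation of the C8a phenol under non-acidic conditions that spare the acetal and the silyl ether, installing the directing group for the lithiation.

Step 7
Reactants: 18 3-(4-methoxyphenyl)propanoic acid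
Product: 20 N-methoxy-3-(4-methoxyphenyl)-N-methylpropanamide, via acyl imidazole 19 (not isolated)
Conditions: CDI, CH2Cl2, rt; then MeNH(OMe)·HCl, rt
Reagents that add atoms: N,O-dimethylhydroxylamine hydrochloride, CNOC.Cl
Why: Amide formation through the acyl imidazole (carbonyldiimidazole activation), the standard preparation of a Weinreb amide.

Step 8
Reactants: 17 2-[4-methoxy-6-(methoxymethoxy)-3-methyl-2-{[tri(propan-2-yl)silyl]oxy}phenyl]-5,5-dimethyl-1,3-dioxane; 20 N-methoxy-3-(4-methoxyphenyl)-N-methylpropanamide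
Product: 23 1-[3-(5,5-dimethyl-1,3-dioxan-2-yl)-6-methoxy-2-(methoxymethoxy)-5-methyl-4-{[tri(propan-2-yl)silyl]oxy}phenyl]-3-(4-methoxyphenyl)propan-1-one, via aryllithium 21 (not isolated), via lithium hemiaminal alkoxide 22 (not isolated)
Conditions: n-BuLi, THF, 0 °C; then 20, −78 → 0 °C; aq. NH4Cl
Reagents that add atoms: none
Why: Directed ortho-metalation at C4a, the only ring hydrogen and the one flanked by the methoxymethoxy and methoxy groups, followed by Weinreb ketone synthesis, in which the chelated tetrahedral adduct prevents a second addition.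

Step 9
Reactants: 23 1-[3-(5,5-dimethyl-1,3-dioxan-2-yl)-6-methoxy-2-(methoxymethoxy)-5-methyl-4-{[tri(propan-2-yl)silyl]oxy}phenyl]-3-(4-methoxyphenyl)propan-1-one
Product: 25 5-methoxy-3-[(4-methoxyphenyl)methyl]-6-methyl-4-oxo-7-{[tri(propan-2-yl)silyl]oxy}-4H-chromene-8-carbaldehyde, via enaminone 24 (not isolated)
Conditions: t-BuOCH(NMe2)2, toluene, 100 °C; evaporate; then 3 M aq. HCl, THF, 50 °C
Reagents that add atoms: tert-butoxybis(dimethylamino)methane (Bredereck's reagent), CN(C)C(OC(C)(C)C)N(C)C; water, O
Why: Aminomethylenation of the ketone α-methylene gives the enaminone, and acid then removes the methoxymethyl group so that the C8a hydroxyl adds to the enaminone carbon and expels dimethylamine (6-endo-trig addition–elimination, the enaminone route to chromones), while the same acid hydrolyses the dioxane to the C8 aldehyde.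

Step 10
Reactants: 25 5-methoxy-3-[(4-methoxyphenyl)methyl]-6-methyl-4-oxo-7-{[tri(propan-2-yl)silyl]oxy}-4H-chromene-8-carbaldehyde
Product: 26 7-hydroxy-5-methoxy-3-[(4-methoxyphenyl)methyl]-6-methyl-4-oxo-4H-chromene-8-carbaldehyde (target)
Conditions: Bu4NF, AcOH, THF, 0 °C
Reagents that add atoms: none
Why: Fluoride-induced cleavage of the aryl silyl ether, which should be fast for the acidic C7 phenol next to the formyl group, with acetic acid buffering to protect the base-sensitive chromone.

**Compound list**

1 | 1-ethoxyprop-1-yne | CC#COCC | starting material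
2 | acetone | CC(C)=O | starting material
3 | ketene | C=C=O | intermediate
4 | 3-ethoxy-2-methylcyclobut-2-en-1-one | CCOC1=C(C)C(=O)C1 | intermediate
5 | 3-methoxy-2-methylcyclobut-2-en-1-one | COC1=C(C)C(=O)C1 | intermediate
6 | 3,3-diethoxyprop-1-yne | CCOC(OCC)C#C | starting material
7 | 2,2-dimethylpropane-1,3-diol | OCC(C)(C)CO | starting material
8 | 2-ethynyl-5,5-dimethyl-1,3-dioxane | C#CC1OCC(C)(C)CO1 | intermediate
9 | [(5,5-dimethyl-1,3-dioxan-2-yl)ethynyl]lithium | [Li]C#CC1OCC(C)(C)CO1 | intermediate
10 | lithium 2-(5,5-dimethyl-1,3-dioxan-2-yl)ethynolate | [Li]OC#CC1OCC(C)(C)CO1 | intermediate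
11 | {[(5,5-dimethyl-1,3-dioxan-2-yl)ethynyl]oxy}tri(propan-2-yl)silane | CC(C)[Si](OC#CC1OCC(C)(C)CO1)(C(C)C)C(C)C | intermediate
12 | 3-methoxy-2-methylbuta-1,3-dien-1-one (vinylketene) | C=C(OC)C(C)=C=O | intermediate
13 | 2-(5,5-dimethyl-1,3-dioxan-2-yl)-4-(1-methoxyethenyl)-4-methyl-3-{[tri(propan-2-yl)silyl]oxy}cyclobut-2-en-1-one (racemic) | C=C(OC)C1(C)C(=O)C(C2OCC(C)(C)CO2)=C1O[Si](C(C)C)(C(C)C)C(C)C | intermediate
14 | (3E)-2-(5,5-dimethyl-1,3-dioxan-2-yl)-5-methoxy-4-methyl-3-{[tri(propan-2-yl)silyl]oxy}hexa-1,3,5-trien-1-one (ketene and vinyl termini cis) | C=C(OC)/C(C)=C(/O[Si](C(C)C)(C(C)C)C(C)C)C(=C=O)C1OCC(C)(C)CO1 | intermediate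
15 | 2-(5,5-dimethyl-1,3-dioxan-2-yl)-5-methoxy-4-methyl-3-{[tri(propan-2-yl)silyl]oxy}cyclohexa-2,4-dien-1-one | O=C1CC(OC)=C(C)C(O[Si](C(C)C)(C(C)C)C(C)C)=C1C1OCC(C)(C)CO1 | intermediate
16 | 2-(5,5-dimethyl-1,3-dioxan-2-yl)-5-methoxy-4-methyl-3-{[tri(propan-2-yl)silyl]oxy}phenol | COc1cc(O)c(C2OCC(C)(C)CO2)c(O[Si](C(C)C)(C(C)C)C(C)C)c1C | intermediate
17 | 2-[4-methoxy-6-(methoxymethoxy)-3-methyl-2-{[tri(propan-2-yl)silyl]oxy}phenyl]-5,5-dimethyl-1,3-dioxane | COCOc1cc(OC)c(C)c(O[Si](C(C)C)(C(C)C)C(C)C)c1C1OCC(C)(C)CO1 | intermediate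
18 | 3-(4-methoxyphenyl)propanoic acid | COc1ccc(CCC(=O)O)cc1 | starting material
19 | 1-(1H-imidazol-1-yl)-3-(4-methoxyphenyl)propan-1-one | COc1ccc(CCC(=O)n2ccnc2)cc1 | intermediate
20 | N-methoxy-3-(4-methoxyphenyl)-N-methylpropanamide | COc1ccc(CCC(=O)N(C)OC)cc1 | intermediate
21 | [3-(5,5-dimethyl-1,3-dioxan-2-yl)-6-methoxy-2-(methoxymethoxy)-5-methyl-4-{[tri(propan-2-yl)silyl]oxy}phenyl]lithium | [Li]c1c(OC)c(C)c(O[Si](C(C)C)(C(C)C)C(C)C)c(C2OCC(C)(C)CO2)c1OCOC | intermediate
22 | lithium 1-[3-(5,5-dimethyl-1,3-dioxan-2-yl)-6-methoxy-2-(methoxymethoxy)-5-methyl-4-{[tri(propan-2-yl)silyl]oxy}phenyl]-1-[methoxy(methyl)amino]-3-(4-methoxyphenyl)propan-1-olate (racemic) | COCOc1c(C2OCC(C)(C)CO2)c(O[Si](C(C)C)(C(C)C)C(C)C)c(C)c(OC)c1C(O[Li])(CCc1ccc(OC)cc1)N(C)OC | intermediate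
23 | 1-[3-(5,5-dimethyl-1,3-dioxan-2-yl)-6-methoxy-2-(methoxymethoxy)-5-methyl-4-{[tri(propan-2-yl)silyl]oxy}phenyl]-3-(4-methoxyphenyl)propan-1-one | COCOc1c(C2OCC(C)(C)CO2)c(O[Si](C(C)C)(C(C)C)C(C)C)c(C)c(OC)c1C(=O)CCc1ccc(OC)cc1 | intermediate
24 | (2E)-3-(dimethylamino)-1-[3-(5,5-dimethyl-1,3-dioxan-2-yl)-6-methoxy-2-(methoxymethoxy)-5-methyl-4-{[tri(propan-2-yl)silyl]oxy}phenyl]-2-[(4-methoxyphenyl)methyl]prop-2-en-1-one | COCOc1c(C2OCC(C)(C)CO2)c(O[Si](C(C)C)(C(C)C)C(C)C)c(C)c(OC)c1C(=O)/C(Cc1ccc(OC)cc1)=C/N(C)C | intermediate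
25 | 5-methoxy-3-[(4-methoxyphenyl)methyl]-6-methyl-4-oxo-7-{[tri(propan-2-yl)silyl]oxy}-4H-chromene-8-carbaldehyde | COc1ccc(Cc2coc3c(C=O)c(O[Si](C(C)C)(C(C)C)C(C)C)c(C)c(OC)c3c2=O)cc1 | intermediate
26 | 7-hydroxy-5-methoxy-3-[(4-methoxyphenyl)methyl]-6-methyl-4-oxo-4H-chromene-8-carbaldehyde | COc1ccc(Cc2coc3c(C=O)c(O)c(C)c(OC)c3c2=O)cc1 | target

**Count**

Total step count: 10. Longest linear sequence: 7 steps (steps 1, 2, 5, 6, 8, 9, 10; the branch through steps 3 and 4 is equally long).

**Steps most likely to fail**

Step 5. The vinylogous-ester stabilisation of cyclobutenone 5 may hold the ring closed up to temperatures at which the siloxyalkyne decomposes or the ketene dimerises, so that the (2+2) addition is outrun. The phenol formed may also be acylated by remaining vinylketene. The fallback generates the same vinylketene at room temperature by a photochemical Wolff rearrangement (the diazo ketone variant of the benzannulation). It sets out from siloxyalkyne 11, with commercial methyl vinyl ether and N-methoxy-N-methylpropanamide in place of 5, and comes back at phenol 16. Methyl vinyl ether is lithiated (t-BuLi, THF, −78 → 0 °C) to (1-methoxyethenyl)lithium F1, which is acylated with the Weinreb amide to 2-methoxypent-1-en-3-one F2. Trifluoroacetylation of its lithium enolate (LiN(SiMe3)2, CF3CO2CH2CF3, THF, −78 °C) gives 1,1,1-trifluoro-5-methoxy-3-methylhex-5-ene-2,4-dione F3. This is treated without purification with MsN3, Et3N and H2O in MeCN to give 4-diazo-2-methoxypent-1-en-3-one F4 (detrifluoroacetylative diazo transfer). Irradiation of F4 with 11 (300 nm, ClCH2CH2Cl, rt) should give vinylketene 12, and brief heating to 80 °C completes the passage through 13, 14 and 15 to 16.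

Step 4. Oxygen transfer to the inductively deactivated acetylide may be slow, silylation may occur on carbon, and the acetal conjugated with the ynol ether may ionise during isolation. The fallback makes the ynolate by carbenoid rearrangement instead of acetylide oxidation. It sets out from diol 7 and commercial ethyl diethoxyacetate and comes back at ynolate 10, which is silylated as in step 4 to 11. Transacetalisation (TsOH·H2O cat., cyclohexane, reflux) gives ethyl 5,5-dimethyl-1,3-dioxane-2-carboxylate F5. Kowalski ester homologation (CH2Br2, lithium 2,2,6,6-tetramethylpiperidide, THF, −78 °C; then LiN(SiMe3)2) converts F5, with loss of ethoxide, into lithium 2,2-dibromo-1-(5,5-dimethyl-1,3-dioxan-2-yl)ethen-1-olate F6. n-BuLi (−78 °C → rt) then effects bromine–lithium exchange and 1,2-shift of the dioxanyl group to give 10.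

Step 8. Proton transfer from the α-methylene of the Weinreb amide to the hindered aryllithium may compete with addition and return 17. The fallback uses a more electrophilic partner and adjusts the oxidation level afterwards. It sets out from 17 (lithiated as before to 21) and comes back at ketone 23. Aryllithium 21 is added to commercial 3-(4-methoxyphenyl)propanal (THF, −78 °C, optionally after transmetalation with CeCl3) to give 1-[3-(5,5-dimethyl-1,3-dioxan-2-yl)-6-methoxy-2-(methoxymethoxy)-5-methyl-4-{[tri(propan-2-yl)silyl]oxy}phenyl]-3-(4-methoxyphenyl)propan-1-ol F7 (racemic). Dess–Martin oxidation (NaHCO3-buffered, CH2Cl2, 0 °C) then gives 23.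

**Further compounds**

F1 | step 5 | (1-methoxyethenyl)lithium | [Li]C(=C)OC
F2 | step 5 | 2-methoxypent-1-en-3-one | C=C(OC)C(=O)CC
F3 | step 5 | 1,1,1-trifluoro-5-methoxy-3-methylhex-5-ene-2,4-dione (racemic) | C=C(OC)C(=O)C(C)C(=O)C(F)(F)F
F4 | step 5 | 4-diazo-2-methoxypent-1-en-3-one | C=C(OC)C(=O)C(C)=[N+]=[N-]
F5 | step 4 | ethyl 5,5-dimethyl-1,3-dioxane-2-carboxylate | CCOC(=O)C1OCC(C)(C)CO1
F6 | step 4 | lithium 2,2-dibromo-1-(5,5-dimethyl-1,3-dioxan-2-yl)ethen-1-olate | [Li]OC(=C(Br)Br)C1OCC(C)(C)CO1
F7 | step 8 | 1-[3-(5,5-dimethyl-1,3-dioxan-2-yl)-6-methoxy-2-(methoxymethoxy)-5-methyl-4-{[tri(propan-2-yl)silyl]oxy}phenyl]-3-(4-methoxyphenyl)propan-1-ol (racemic) | COCOc1c(C2OCC(C)(C)CO2)c(O[Si](C(C)C)(C(C)C)C(C)C)c(C)c(OC)c1C(O)CCc1ccc(OC)cc1
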